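If two flasks share a partner charge and differ in catalyst, what should they be compared by?

the same everywhere: left-handed substrate 0.050 M; right-handed substrate 0.050 M

|  | partner | catalyst | remark | time |
|---|---|---|---|---|
| blue | 1.5 equiv | 1.3 mol% | run made earlier |  |
| ochre | 1.5 equiv | 6.1 mol% | run made earlier |  |
| winter | 1.50 equiv | 1 mol% |  | 8.0 d |
| noon | 1.50 equiv | 4 mol% |  | 8.0 d |

- blue (time / d: right-handed substrate / %, left-handed substrate / %): 0.333: 49.8, 41.2; 1.04: 49.4, 28.2; 1.67: 49.6, 21.7; 3.00: 48.8, 15.2; 4.00: 48.6, 11.6
- ochre (time / d: right-handed substrate / %, left-handed substrate / %): 0.833: 48.2, 10.9; 1.67: 48.2, 4.3; 2.50: 47.0, 1.4; 3.00: 47.3, 1.9; 4.00: 46.9, 0.2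

(readings scatter by 0.5 percentage points)

- catalyst is single-handed; left-handed substrate and right-handed substrate are mirror images of each other, charged as a racemate, each of them at the stated concentration
- an excess is the difference of the two amounts in percent of their sum
- an excess is below zero if the other one leads

- which one finishes higher in excess of right-handed substrate over left-handed substrate among what is left of the two ("neither" within 2 percentage points) (winter / noon / neither)
- excess of right-handed substrate over left-handed substrate among what is left of the two at the end, winter
- excess of right-handed substrate over left-handed substrate among what is left of the two at the end, noon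

What do the runs show? In ochre the right-handed substrate goes from 48.2% to 46.9%, while the left-handed substrate goes from 10.9% to 0.2%. So the excess hangs on how far the left-handed substrate has fallen.

And your yardstick? The catalyst dose. Noon has 6.15 and winter 1.54, where catalyst dose means loading times time, divided by that product for blue at its last reading.

Does it work? Blue at one dose leaves 11.6%. Ochre at 0.833 d stands at 0.977 and leaves 10.9%, so the two runs meet, given a scatter of 0.5 percentage points per reading.

Then winter? Its dose lies between ochre's first two readings, the second at 1.96. Interpolating the logarithm gives 6.40% of left-handed substrate, so my excess is 76.5%.

And noon? Its dose is larger than ochre's last, 4.69, and that reading, 0.2%, already lies within the scatter of zero. I expect noon close to full excess, well above winter.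

Where is this weak? Both earlier runs hold 1.5 equiv of partner, so they cannot show what the dose owes to [partner]. The yardstick was tested at that charge, which winter and noon share.

The forecast says noon, with 76% for winter and 99.7% for noon, on the ground that “the curves overlap on catalyst × time”. On winter it stands just below my figure.

The flask gives noon: winter ends at 73.1% and noon at 98.6%.

    partner + catalyst + left-handed substrate → catalyst + left-handed product (k = 520 M⁻² h⁻¹)
    partner + catalyst + right-handed substrate → catalyst + right-handed product (k = 7.20 M⁻² h⁻¹)
    left-handed product ⇌ right-handed product (k = 0.0240 h⁻¹)
    partner → decomposed reagent (k = 0.00120 h⁻¹)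

Taking noon's loading back to winter's brings its excess from 98.6% to 73.1%, so the step in dose from 1.54 to 6.15 may be called the main reason noon leads. Yet equal dose gives no equal flask at a smaller partner charge. A neighbour of noon charged with 0.600 equiv of partner has the same dose of 6.15, but there partner is the limiting reagent, down to 0.43% of its charge. That neighbour keeps 43% of its left-handed substrate and ends at an excess of 39.0%.

The earlier runs and the new flask were computed with made-up constants, and the scatter is random.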